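Numbering follows the kaurane skeleton (C8 quaternary bridgehead, C9 ketone, C11/C12 ring CH2, C13 bridgehead CH, C14 one-carbon bridge, C15 CH2, C16 methylidene carbon; C7–C6–C5 chain; ring A = C1–C5, C10; C19 lactone carbonyl).

The strategy rests on the 1,5-relation of the C9 ketone and C16 (a masked ketone) along C9–C11–C12–C13–C16. These atoms sit in the bicyclo[3.2.1]octane made of the six-membered ring C8–C9–C11–C12–C13–C14 and the five-membered ring C8–C15–C16–C13–C14. That pattern is the retron of an enone–alkene [2+2] photocycloaddition followed by retro-aldol opening.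
Target ⇒ (C9 re-oxidation, C3 acetate, C3 ketone reduction) ring A keto lactone ⇒ cut C3–C4 and C19–O (Dieckmann/translactonisation) to a C10 butenolide with a C4 ester ⇒ cut C5–C10 (catalytic vinylogous Mukaiyama–Michael) to an enal and a 5-methyl-2-silyloxyfuran.
Enal ⇒ C5 aldehyde ⇒ 6-methylidene ketone ⇒ bicyclo[3.2.1]octane-2,6-dione ⇒ (re-join C11–C16, cut C13–C16 and C11–C12) 5-allyl-3-acetoxycyclopentenone. Its C8 centre comes from a palladium-catalysed decarboxylative allylation of a cyclopentane-1,3-dione vinylogous ester.
Ring order: purchased cyclopentane ring (later sacrificed) → five-membered ring C8–C15–C16–C13–C14 plus cyclobutane → six-membered ring by fragmentation → butenolide → ring A carbocycle and 19,10-lactone in one operation.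

Key step: step 7

Assumption: the sense of induction in steps 4 and 15 is taken to follow that of simple 2-alkylcycloalkanone enolates and β-alkyl enals. Both antipodes of the ligand and of the amine are commercial, so a reversed sense would be met by exchanging them.

Step 1
Reactants: 1 cyclopentane-1,3-dione
Product: 2 3-isobutoxycyclopent-2-en-1-one
Conditions: i-BuOH, p-toluenesulfonic acid monohydrate (cat.), toluene, reflux, Dean–Stark
Reagents that add atoms: isobutanol, CC(C)CO
Why: Acid-catalysed vinylogous esterification with azeotropic removal of water converts the enolised dione into its isobutyl enol ether, which leaves the future C8 (α′) as the only kinetically acidic site.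

Step 2
Reactants: 2 3-isobutoxycyclopent-2-en-1-one; 3 allyl chloroformate
Product: 4 allyl 4-isobutoxy-2-oxocyclopent-3-ene-1-carboxylate (racemic, configurationally labile)
Conditions: LiN(i-Pr)2 (2.1 equiv), THF, −78 °C; then 3, −78 → −30 °C
Reagents that add atoms: none
Why: Kinetic α′-deprotonation of the vinylogous ester followed by Claisen-type C-acylation with the chloroformate gives the β-keto ester, and the second equivalent of amide base absorbs its acidic proton so that the enolate of 2 is not consumed as a base.

Step 3
Reactants: 4 allyl 4-isobutoxy-2-oxocyclopent-3-ene-1-carboxylate; 5 (3-bromopropoxy)(tert-butyl)dimethylsilane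
Product: 6 allyl 1-[3-(tert-butyldimethylsilyloxy)propyl]-4-isobutoxy-2-oxocyclopent-3-ene-1-carboxylate (racemic)
Conditions: Cs2CO3, NaI (cat.), MeCN, 60 °C
Reagents that add atoms: none
Why: The soft caesium enolate of the β-keto ester is alkylated at carbon by the primary halide (SN2 with in situ Finkelstein exchange), which builds the fully substituted C8 in racemic form, its configuration being erased in step 4.

Step 4
Reactants: 6 racemic quaternary allyl β-keto ester
Product: 7 (S)-5-allyl-5-[3-(tert-butyldimethylsilyloxy)propyl]-3-isobutoxycyclopent-2-en-1-one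
Conditions: Pd2(dba)3 (2.5 mol %), (R)-4-tert-butyl-2-[2-(diphenylphosphino)phenyl]-4,5-dihydrooxazole ((R)-t-BuPHOX, 6.5 mol %), toluene, 30 °C
Reagents that add atoms: none
Why: Decarboxylative asymmetric allylic alkylation (Tsuji–Trost type): zerovalent palladium ionises the allyl ester, loss of CO2 gives an achiral enolate so that both enantiomers of 6 converge, and allyl transfer inside the PHOX pocket sets C8, the (R)-ligand being chosen because the (S)-ligand delivers allyl to the opposite enolate face in 2-alkylcycloalkanone enolates.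

Step 5
Reactants: 7 (S)-allyl vinylogous ester
Product: 8 (S)-4-allyl-4-[3-(tert-butyldimethylsilyloxy)propyl]cyclopentane-1,3-dione
Conditions: NaOH (2 M aq.), THF/MeOH, 50 °C; then cold 1 M HCl to pH 4–5, immediate extraction
Reagents that add atoms: sodium hydroxide, [Na+].[OH-]
Why: Vinylogous saponification by addition–elimination of hydroxide at C16 frees the dione as its stable enolate, and base is used in place of the customary aqueous acid because the latter would strip the primary silyl ether.

Step 6
Reactants: 8 (S)-4-allyl-4-(silyloxypropyl)cyclopentane-1,3-dione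
Product: 9 (S)-3-acetoxy-5-allyl-5-[3-(tert-butyldimethylsilyloxy)propyl]cyclopent-2-en-1-one
Conditions: Ac2O (1.1 equiv), Et3N, CH2Cl2, 0 °C
Reagents that add atoms: acetic anhydride, CC(=O)OC(C)=O
Why: O-Acylation of the ambident dione enolate should take place at the oxygen on C16, which is remote from the quaternary C8, rather than at the neopentyl oxygen on C9, and the absence of a nucleophilic acyl-transfer catalyst avoids O-to-C acetyl migration.

Step 7
Reactants: 9 (S)-3-acetoxy-5-allyl-5-[3-(tert-butyldimethylsilyloxy)propyl]cyclopent-2-en-1-one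
Product: 11 (1S,5R)-1-[3-(tert-butyldimethylsilyloxy)propyl]bicyclo[3.2.1]octane-2,6-dione, via tricyclic cyclobutyl acetate 10 (not isolated)
Conditions: hν (medium-pressure mercury lamp, Pyrex, λ > 290 nm), degassed MeCN (0.01 M), 10 °C; evaporate; K2CO3 (0.3 equiv), MeOH, 0 °C → rt
Reagents that add atoms: none
Why: Excitation of the acetoxy enone and intersystem crossing give the triplet, whose β-carbon C16 bonds to the internal alkene carbon C13, and after spin inversion the 1,4-biradical (α-acyl radical at C11, primary radical at C12) collapses by C11–C12 bonding to the cyclobutane C11–C16–C13–C12 of 10; catalytic K2CO3 in methanol then takes off the acetyl group and the cyclobutanolate opens by retro-aldol cleavage of C11–C16, a bond aligned with the C9 carbonyl and loaded with four-ring strain. This is an intramolecular de Mayo reaction: the enol acetate of cyclopentane-1,3-dione is a classical partner in the intermolecular version, and 6-allylcyclohex-2-enones, the closest α′-allyl enones, are known to photocyclise in the same orientation (internal alkene carbon to the enone β-carbon). The five-membered ring C8–C15–C16–C13–C14 closes in the 5-exo mode over the three-atom tether C15–C8–C14, the cyclobutane closes by radical recombination, and the six-membered ring C8–C9–C11–C12–C13–C14 is completed by the C11–C12 bond and set free as a normal ring only when C11–C16 is cut. C13, the one new stereocentre that survives, is controlled by C8: the allyl arm reaches only the enone face on which it stands and C12 must lie endo in the norbornane-like biradical to meet C11, so (8S) leads to (13R), while C11 and C16 lose their stereogenicity on fragmentation. The selectivity required is regiochemical, C13 to C16 and not to C11; both are five-ring closures, but bonding at C11 would turn C9 into the sp2 one-atom bridge of a bicyclo[2.2.1]heptane and give up the α-acyl stabilisation of the remaining ring radical, whereas bonding at C16 keeps C9 in a two-atom bridge. Pyrex-filtered light, high dilution and exclusion of oxygen are meant to hold back the photochemical 1,3-acetyl shift and intermolecular dimerisation.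

Step 8
Reactants: 11 bicyclo[3.2.1]octane-2,6-dione
Product: 12 (1S,5R)-1-[3-(tert-butyldimethylsilyloxy)propyl]-6-methylidenebicyclo[3.2.1]octan-2-one
Conditions: Ph3PCH3Br (1.15 equiv), KOt-Bu (1.1 equiv), THF, 0 °C; then 11, −20 → 0 °C
Reagents that add atoms: methyltriphenylphosphonium bromide, C[P+](c1ccccc1)(c1ccccc1)c1ccccc1.[Br-]
Why: Wittig methylenation with about one equivalent of ylide should pick the cyclopentanone carbonyl C16, flanked by CH2 and CH, over C9, which is shielded by the adjacent quaternary C8.

Step 9
Reactants: 12 6-methylidene ketone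
Product: 13 (1S,2S,5R)-1-[3-(tert-butyldimethylsilyloxy)propyl]-6-methylidenebicyclo[3.2.1]octan-2-ol
Conditions: NaBH4, MeOH, 0 °C → rt
Reagents that add atoms: none
Why: Borohydride reduction masks C9, whose α-protons and carbonyl would interfere in steps 18, 19 and 21; hydride should arrive from the face of the one-carbon bridge C14, away from the C15–C16 bridge, to give the equatorial (9S) alcohol, a centre that is erased again in step 24.

Step 10
Reactants: 13 C9 alcohol
Product: 14 bis(tert-butyldimethylsilyl) ether of 13
Conditions: TBSOTf, 2,6-lutidine, CH2Cl2, 0 °C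
Reagents that add atoms: tert-butyldimethylsilyl trifluoromethanesulfonate, CC(C)(C)[Si](C)(C)OS(=O)(=O)C(F)(F)F
Why: Silylation with the triflate and a hindered pyridine base is the standard way to protect a neopentyl secondary alcohol.

Step 11
Reactants: 14 bis-silyl ether
Product: 15 3-[(1S,2S,5R)-2-(tert-butyldimethylsilyloxy)-6-methylidenebicyclo[3.2.1]octan-1-yl]propan-1-ol
Conditions: camphor-10-sulfonic acid (10 mol %), MeOH/CH2Cl2 1:1, 0 °C
Reagents that add atoms: none
Why: Acid-catalysed methanolysis discriminates on steric grounds, so that the primary silyl ether is cleaved while the secondary one next to the quaternary C8 stays.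

Step 12
Reactants: 15 primary alcohol
Product: 16 3-[(1S,2S,5R)-2-(tert-butyldimethylsilyloxy)-6-methylidenebicyclo[3.2.1]octan-1-yl]propanal (C5 aldehyde)
Conditions: DMP (1,1,1-triacetoxy-1,1-dihydro-1,2-benziodoxol-3(1H)-one), CH2Cl2, 0 °C → rt
Reagents that add atoms: none
Why: The Dess–Martin oxidation stops at the aldehyde under near-neutral conditions that leave the exocyclic alkene and the silyl ether untouched.

Step 13
Reactants: 16 C5 aldehyde
Product: 17 (E)-5-[(1S,2S,5R)-2-(tert-butyldimethylsilyloxy)-6-methylidenebicyclo[3.2.1]octan-1-yl]pent-2-enal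
Conditions: Ph3P=CHCHO, toluene, 80 °C
Reagents that add atoms: (triphenylphosphoranylidene)acetaldehyde, O=CC=P(c1ccccc1)(c1ccccc1)c1ccccc1
Why: Wittig olefination with the stabilised formyl ylide extends the chain by C4 and C19 and should give the (E)-enal.

Step 14
Reactants: 18 α-angelica lactone (5-methylfuran-2(3H)-one)
Product: 19 trimethyl[(5-methylfuran-2-yl)oxy]silane
Conditions: TMSCl, Et3N, Et2O, 0 °C → rt; filter, distil
Reagents that add atoms: chlorotrimethylsilane, C[Si](C)(C)Cl
Why: Soft enolisation and O-silylation of the β,γ-unsaturated lactone give the aromatic 2-silyloxyfuran, the vinylogous nucleophile that carries C1, C2, C3, C10 and C20.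

Step 15
Reactants: 17 (E)-enal; 19 trimethyl[(5-methylfuran-2-yl)oxy]silane
Product: 20 (3S)-3-[(2R)-2-methyl-5-oxo-2,5-dihydrofuran-2-yl]-5-[(1S,2S,5R)-2-(tert-butyldimethylsilyloxy)-6-methylidenebicyclo[3.2.1]octan-1-yl]pentanal (syn adduct; C5 and C10 arranged in space as in the target)
Conditions: (2R,5R)-5-benzyl-2-tert-butyl-3-methylimidazolidin-4-one (20 mol %), 2,4-dinitrobenzoic acid (20 mol %), H2O (2 equiv), CH2Cl2, −60 °C
Reagents that add atoms: none
Why: Iminium-catalysed vinylogous Mukaiyama–Michael addition: the amine forms the (E)-iminium ion of 17 with one face covered by its benzyl group, the furan attacks C5 through its methyl-bearing carbon in the syn mode known for 5-methyl-2-silyloxyfurans and β-alkyl enals, and so the catalyst alone, not the remote C8 and C13, sets C5 (S) and the oxygenated quaternary C10 with C6 and the ring oxygen in the relation that becomes trans on ring A.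

Step 16
Reactants: 20 butenolide aldehyde
Product: 21 the corresponding C19 carboxylic acid
Conditions: NaClO2, NaH2PO4, 2-methyl-2-butene, t-BuOH/H2O, 0 °C → rt
Reagents that add atoms: sodium chlorite, [Na+].[O-]Cl=O
Why: The Pinnick oxidation takes the aldehyde C19 to the acid without touching the alkenes, since the hypochlorite formed is trapped by 2-methyl-2-butene.

Step 17
Reactants: 21 butenolide acid
Product: 22 the corresponding C19 methyl ester
Conditions: MeI, K2CO3, DMF, rt
Reagents that add atoms: iodomethane, CI
Why: Carboxylate SN2 alkylation gives the methyl ester under conditions too mild to affect the butenolide, which has no γ-hydrogen.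

Step 18
Reactants: 22 butenolide methyl ester
Product: 23 C4-methylated butenolide methyl ester (both C4 epimers; C5 and C10 unchanged)
Conditions: LiN(i-Pr)2 (1.05 equiv), THF/DMPU, −78 °C, 15 min; MeI (5 equiv), −78 °C
Reagents that add atoms: iodomethane, CI
Why: Ester enolate alkylation: C4–H2 is the only acidic site of 22, and at −78 °C in the presence of DMPU methylation is expected to outrun attack on the lactone carbonyl; the epimer mixture at C4 is of no consequence because C4 is planarised in step 19.

Step 19
Reactants: 23 C4-methyl butenolide ester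
Product: 25 ring A enone lactone (3-oxo-1-ene 19,10-lactone; 4S,5S,10S; C9 silyl ether), via hydroxy keto ester 24 (not isolated)
Conditions: LiN(i-Pr)2 (1.3 equiv), THF, −78 → −10 °C; AcOH, −78 °C
Reagents that add atoms: none
Why: Dieckmann condensation with translactonisation: C4–H is the only acidic C–H of 23, its enolate adds to the lactone carbonyl C3 through a 7-oxabicyclo[2.2.1]heptene-type tetrahedral intermediate, C3–O cleavage frees the C10 alkoxide of 24, and only the C4 epimer with the ester cis to that alkoxide can lactonise with loss of methoxide, the other returning to the enolate by retro-Claisen attack of the alkoxide on C3, so that C4 is set (S) by the C10 oxygen.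

Step 20
Reactants: 25 ring A enone lactone
Product: 26 ring A saturated 3-keto 19,10-lactone
Conditions: Cu(OAc)2·H2O (5 mol %), 1,2-bis(diphenylphosphino)benzene (5 mol %), (EtO)2MeSiH, t-BuOH, toluene, rt
Reagents that add atoms: none
Why: Ligated copper hydride adds in the 1,4-sense to the enone only (catalytic conjugate reduction with a silane), so that C1=C2 is saturated while the unactivated C16 methylidene, the lactone and the silyl ether remain.

Step 21
Reactants: 26 3-keto lactone
Product: 27 (3S)-3-hydroxy 19,10-lactone
Conditions: LiBH(s-Bu)3 (1.5 equiv), THF, −78 °C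
Reagents that add atoms: none
Why: Diastereoselective ketone reduction with a bulky trialkylborohydride: the C6 chain on the one-carbon bridge C5 hangs over the C1–C2–C3 bridge and closes that face of C3=O, so hydride comes from the side of the flat lactone bridge and the hydroxyl ends up axial, syn to C5 (3S).

Step 22
Reactants: 27 3-hydroxy lactone
Product: 28 (3S)-3-acetoxy 19,10-lactone, C9 silyl ether
Conditions: Ac2O, 4-(dimethylamino)pyridine, pyridine, 40 °C
Reagents that add atoms: acetic anhydride, CC(=O)OC(C)=O
Why: Nucleophile-catalysed acetylation overcomes the hindrance of the axial neopentyl alcohol.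

Step 23
Reactants: 28 acetate silyl ether
Product: 29 (9S)-9-hydroxy 3-acetoxy 19,10-lactone
Conditions: HF·pyridine, THF/pyridine, 0 °C → rt
Reagents that add atoms: none
Why: Fluoride-driven desilylation under mildly acidic conditions frees the C9 alcohol without acetate cleavage, lactone opening or migration of the exocyclic double bond.

Step 24
Reactants: 29 C9 alcohol
Product: 30 target CNP0204681.1 (3S,4S,5S,8S,10S,13R)
Conditions: DMP, CH2Cl2, rt
Reagents that add atoms: none
Why: The Dess–Martin oxidation restores the C9 ketone and removes the auxiliary C9 stereocentre, giving the target.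

Compound list
1 | cyclopentane-1,3-dione | O=C1CCC(=O)C1 | starting material
2 | 3-isobutoxycyclopent-2-en-1-one | CC(C)COC1=CC(=O)CC1 | intermediate
3 | allyl chloroformate | C=CCOC(Cl)=O | starting material
4 | allyl 4-isobutoxy-2-oxocyclopent-3-ene-1-carboxylate (racemic) | C=CCOC(=O)C1CC(OCC(C)C)=CC1=O | intermediate
5 | (3-bromopropoxy)(tert-butyl)dimethylsilane | CC(C)(C)[Si](C)(C)OCCCBr | starting material
6 | allyl 1-[3-(tert-butyldimethylsilyloxy)propyl]-4-isobutoxy-2-oxocyclopent-3-ene-1-carboxylate (racemic) | C=CCOC(=O)C1(CCCO[Si](C)(C)C(C)(C)C)CC(OCC(C)C)=CC1=O | intermediate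
7 | (S)-5-allyl-5-[3-(tert-butyldimethylsilyloxy)propyl]-3-isobutoxycyclopent-2-en-1-one | C=CC[C@@]1(CCCO[Si](C)(C)C(C)(C)C)CC(OCC(C)C)=CC1=O | intermediate
8 | (S)-4-allyl-4-[3-(tert-butyldimethylsilyloxy)propyl]cyclopentane-1,3-dione | C=CC[C@@]1(CCCO[Si](C)(C)C(C)(C)C)CC(=O)CC1=O | intermediate
9 | (S)-3-acetoxy-5-allyl-5-[3-(tert-butyldimethylsilyloxy)propyl]cyclopent-2-en-1-one | C=CC[C@@]1(CCCO[Si](C)(C)C(C)(C)C)CC(OC(C)=O)=CC1=O | intermediate
10 | 6-acetoxy-1-[3-(tert-butyldimethylsilyloxy)propyl]tricyclo[3.2.1.0(3,6)]octan-2-one (photoadduct, not isolated) | O=C1[C@@H]2C[C@@H]3C[C@@]1(CCCO[Si](C)(C)C(C)(C)C)C[C@]23OC(C)=O | intermediate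
11 | (1S,5R)-1-[3-(tert-butyldimethylsilyloxy)propyl]bicyclo[3.2.1]octane-2,6-dione | O=C1C[C@]2(CCCO[Si](C)(C)C(C)(C)C)C[C@H]1CCC2=O | intermediate
12 | (1S,5R)-1-[3-(tert-butyldimethylsilyloxy)propyl]-6-methylidenebicyclo[3.2.1]octan-2-one | C=C1C[C@]2(CCCO[Si](C)(C)C(C)(C)C)C[C@H]1CCC2=O | intermediate
13 | (1S,2S,5R)-1-[3-(tert-butyldimethylsilyloxy)propyl]-6-methylidenebicyclo[3.2.1]octan-2-ol | C=C1C[C@]2(CCCO[Si](C)(C)C(C)(C)C)C[C@H]1CC[C@@H]2O | intermediate
14 | bis(tert-butyldimethylsilyl) ether of 13 | C=C1C[C@]2(CCCO[Si](C)(C)C(C)(C)C)C[C@H]1CC[C@@H]2O[Si](C)(C)C(C)(C)C | intermediate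
15 | 3-[(1S,2S,5R)-2-(tert-butyldimethylsilyloxy)-6-methylidenebicyclo[3.2.1]octan-1-yl]propan-1-ol | C=C1C[C@]2(CCCO)C[C@H]1CC[C@@H]2O[Si](C)(C)C(C)(C)C | intermediate
16 | 3-[(1S,2S,5R)-2-(tert-butyldimethylsilyloxy)-6-methylidenebicyclo[3.2.1]octan-1-yl]propanal | C=C1C[C@]2(CCC=O)C[C@H]1CC[C@@H]2O[Si](C)(C)C(C)(C)C | intermediate
17 | (E)-5-[(1S,2S,5R)-2-(tert-butyldimethylsilyloxy)-6-methylidenebicyclo[3.2.1]octan-1-yl]pent-2-enal | C=C1C[C@]2(CC/C=C/C=O)C[C@H]1CC[C@@H]2O[Si](C)(C)C(C)(C)C | intermediate
18 | α-angelica lactone (5-methylfuran-2(3H)-one) | CC1=CCC(=O)O1 | starting material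
19 | trimethyl[(5-methylfuran-2-yl)oxy]silane | Cc1ccc(O[Si](C)(C)C)o1 | intermediate
20 | syn Michael adduct, C19 aldehyde with C10 butenolide | C=C1C[C@]2(CC[C@@H](CC=O)[C@@]3(C)OC(=O)C=C3)C[C@H]1CC[C@@H]2O[Si](C)(C)C(C)(C)C | intermediate
21 | C19 carboxylic acid of 20 | C=C1C[C@]2(CC[C@@H](CC(=O)O)[C@@]3(C)OC(=O)C=C3)C[C@H]1CC[C@@H]2O[Si](C)(C)C(C)(C)C | intermediate
22 | C19 methyl ester of 21 | C=C1C[C@]2(CC[C@@H](CC(=O)OC)[C@@]3(C)OC(=O)C=C3)C[C@H]1CC[C@@H]2O[Si](C)(C)C(C)(C)C | intermediate
23 | C4-methyl ester (C4 epimers) | C=C1C[C@]2(CC[C@@H](C(C)C(=O)OC)[C@@]3(C)OC(=O)C=C3)C[C@H]1CC[C@@H]2O[Si](C)(C)C(C)(C)C | intermediate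
24 | 10-hydroxy-3-oxo-1-ene 19-methyl ester (ring A closed, not isolated) | C=C1C[C@]2(CC[C@H]3[C@](C)(C(=O)OC)C(=O)C=C[C@]3(C)O)C[C@H]1CC[C@@H]2O[Si](C)(C)C(C)(C)C | intermediate
25 | ring A enone 19,10-lactone | C=C1C[C@]2(CC[C@H]3[C@]4(C)C(=O)O[C@@]3(C)C=CC4=O)C[C@H]1CC[C@@H]2O[Si](C)(C)C(C)(C)C | intermediate
26 | ring A 3-keto 19,10-lactone | C=C1C[C@]2(CC[C@H]3[C@]4(C)C(=O)O[C@@]3(C)CCC4=O)C[C@H]1CC[C@@H]2O[Si](C)(C)C(C)(C)C | intermediate
27 | (3S)-3-hydroxy 19,10-lactone | C=C1C[C@]2(CC[C@H]3[C@]4(C)C(=O)O[C@@]3(C)CC[C@@H]4O)C[C@H]1CC[C@@H]2O[Si](C)(C)C(C)(C)C | intermediate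
28 | (3S)-3-acetoxy 19,10-lactone, C9 silyl ether | C=C1C[C@]2(CC[C@H]3[C@]4(C)C(=O)O[C@@]3(C)CC[C@@H]4OC(C)=O)C[C@H]1CC[C@@H]2O[Si](C)(C)C(C)(C)C | intermediate
29 | (9S)-9-hydroxy 3-acetoxy 19,10-lactone | C=C1C[C@]2(CC[C@H]3[C@]4(C)C(=O)O[C@@]3(C)CC[C@@H]4OC(C)=O)C[C@H]1CC[C@@H]2O | intermediate
30 | CNP0204681.1 | C=C1C[C@]2(CC[C@H]3[C@]4(C)C(=O)O[C@@]3(C)CC[C@@H]4OC(C)=O)C[C@H]1CCC2=O | target

Total step count: 24. Longest linear sequence: 23 (steps 1–13 and 15–24; step 14 is a one-step side branch).

Steps most likely to fail

1. Step 7.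
- What may go wrong: the first bond may form from C13 to C11 instead of C16. Closure to the strained tricycle may also be slow enough for acetyl migration or oligomerisation to take over.
- Fallback: it makes the same bonds one at a time in the ground state, sets out from 9 and comes back at 11.
- The allyl group of 9 is epoxidised with m-chloroperbenzoic acid, the enol acetate double bond being deactivated by the ketone. This gives the terminal epoxide F1.
- (C5H5)2TiCl (trivalent titanium), made from (C5H5)2TiCl2 and zinc dust, opens the epoxide to the secondary C13 radical. As a nucleophilic radical it can add only to the enone β-carbon C16 (5-exo, Giese-type). Reduction of the α-acyl radical and work-up give the hydroxymethyl bicyclo[2.2.1]heptanone F2.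
- K2CO3 in methanol removes the acetate, and retro-aldol cleavage of C11–C16 gives the acetyl hydroxymethyl cyclopentanone F3.
- Mesylation and elimination (MsCl, Et3N, then 1,8-diazabicyclo[5.4.0]undec-7-ene) lead to the α-methylidene cyclopentanone F4.
- A substoichiometric amount of KOt-Bu closes C11–C12 by intramolecular Michael addition of the methyl ketone enolate, C13 being fixed by the bridge, to give 11.

2. Step 19.
- What may go wrong: deprotonation at the hindered C4–H may be sluggish, the enolate may stall before the oxa-bridged tetrahedral intermediate, or the liberated methoxide may re-open the β-keto lactone.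
- Fallback: it makes the lactone first and closes the carbocycle afterwards, sets out from 23 and comes back at 26.
- The butenolide of 23 is saturated with the copper hydride system of step 20 to the saturated lactone ester F5.
- MeNH(OMe)·HCl and i-PrMgCl open the unhindered γ-lactone at C3. The freed C10 alkoxide closes on the C19 ester to give the 19,10-lactone N-methoxy-N-methylamide F6.
- In F6 the lactone C4–H is far more acidic than the amide C2–H. LiN(i-Pr)2 therefore forms the C4 enolate, which acylates on the amide delivered from the C10 side chain.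
- The chelated tetrahedral intermediate survives until the quench, so no alkoxide is released in the presence of the product. C4 is set by the tether, and 26 results.

3. Step 18.
- What may go wrong: the unhindered ester enolate may close on the butenolide carbonyl before it is methylated, or it may be methylated twice.
- Fallback: it introduces the methyl group without any enolate, sets out from 20 and comes back at 23.
- Aldehyde 20 is α-methylenated with aqueous formaldehyde, catalytic pyrrolidine and propionic acid in i-PrOH (Mannich condensation–elimination) to the α-methylidene aldehyde F7.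
- The enal double bond alone is reduced with Bu3SnH, Pd(PPh3)4 (cat.) and AcOH, conditions under which unsaturated esters and lactones react poorly. This gives the α-methyl aldehyde F8.
- Pinnick oxidation as in step 16 gives the α-methyl acid F9, and MeI/K2CO3 as in step 17 gives 23.

Further compounds
F1 | step 7 | (5S)-3-acetoxy-5-(oxiran-2-ylmethyl)-5-[3-(tert-butyldimethylsilyloxy)propyl]cyclopent-2-en-1-one (epoxide epimers) | C1OC1C[C@@]2(CCCO[Si](C)(C)C(C)(C)C)CC(OC(C)=O)=CC2=O
F2 | step 7 | 4-acetoxy-5-(hydroxymethyl)-1-[3-(tert-butyldimethylsilyloxy)propyl]bicyclo[2.2.1]heptan-2-one (C13 epimers) | O=C1C[C@@]2(OC(C)=O)C[C@]1(CCCO[Si](C)(C)C(C)(C)C)CC2CO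
F3 | step 7 | 4-acetyl-4-[3-(tert-butyldimethylsilyloxy)propyl]-2-(hydroxymethyl)cyclopentan-1-one (C13 epimers) | CC(=O)[C@]1(CCCO[Si](C)(C)C(C)(C)C)CC(=O)C(CO)C1
F4 | step 7 | 4-acetyl-4-[3-(tert-butyldimethylsilyloxy)propyl]-2-methylidenecyclopentan-1-one | CC(=O)[C@]1(CCCO[Si](C)(C)C(C)(C)C)CC(=O)C(=C)C1
F5 | step 19 | saturated C3 γ-lactone with C4-methyl C19 methyl ester (C4 epimers) | C=C1C[C@]2(CC[C@@H](C(C)C(=O)OC)[C@@]3(C)OC(=O)CC3)C[C@H]1CC[C@@H]2O[Si](C)(C)C(C)(C)C
F6 | step 19 | monocyclic 19,10-lactone with C3 N-methoxy-N-methylamide side chain (C4 epimers) | C=C1C[C@]2(CC[C@H]3C(C)C(=O)O[C@@]3(C)CCC(=O)N(C)OC)C[C@H]1CC[C@@H]2O[Si](C)(C)C(C)(C)C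
F7 | step 18 | α-methylidene aldehyde of 20 | C=C1C[C@]2(CC[C@@H](C(=C)C=O)[C@@]3(C)OC(=O)C=C3)C[C@H]1CC[C@@H]2O[Si](C)(C)C(C)(C)C
F8 | step 18 | α-methyl aldehyde (C4 epimers) | C=C1C[C@]2(CC[C@@H](C(C)C=O)[C@@]3(C)OC(=O)C=C3)C[C@H]1CC[C@@H]2O[Si](C)(C)C(C)(C)C
F9 | step 18 | α-methyl carboxylic acid (C4 epimers) | C=C1C[C@]2(CC[C@@H](C(C)C(=O)O)[C@@]3(C)OC(=O)C=C3)C[C@H]1CC[C@@H]2O[Si](C)(C)C(C)(C)C
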